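## The problem

Locants: unprimed for the 5,7-dioxygenated chromanone (ring A), primed for the 5′,6′,7′,8′-tetraoxygenated one (ring A′).

- The target is two 4-aryl-3,4-dihydrocoumarins joined through C3–C3′. It has four contiguous stereocentres, C4, C3, C3′ and C4′, with configuration 3S,4R,3′S,4′R.
- In each lactone the C4 aryl group and the C3 substituent are cis. This is expected to be the less stable arrangement, and C3 and C3′ are both α to an aryl ester carbonyl. Both centres must therefore be set kinetically and kept away from base afterwards.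
- Only C3 can pass information on to C3′. C4 and C4′ are too far apart to control each other, so each half needs its own control element.
- Eight phenols must be unmasked at the end. Four of them sit on one ring as an air-sensitive 1,2,3,4-tetrahydroxybenzene, so deprotection must be last and acidic.
- Both ortho positions of C4a (and of C4a′) carry oxygen and each arene is locally symmetric. Either ortho oxygen can close the lactone, so phenol regiochemistry is not an issue.
- The enabling feature lies in ring A. C4a carries C4 and sits between the oxygenated carbons C8a and C5, with the third oxygen on C7. This is the pattern formed when an oxygen-substituted alkyne is joined to a 3-alkoxy vinylketene, so ring A can be grown on C4 after the sp3 centres are in place.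

## Retrosynthesis

**34 to 32.** Only C–O bonds are cut: six methyl ethers, one ethyl ether (34 from 33) and one silyl ether (33 from 32). Keeping all phenols masked to the end protects the tetraoxygenated ring from oxidation. The aryl silyl ether is removed first and under acidic fluoride, so the free polyphenol never meets base. The forward step needs one Lewis acid that cleaves seven ethers without touching the lactones.

**32 to 23 and 29.** Ring A′ lactone is opened at C3′–C4′ and O1′–C2′. This gives the (chromanon-3-yl)acetic acid 23 and the ortho-quinone methide 31, stored as its sulfinate adduct 29. The neighbouring cut, C3–C3′, would mean joining two stereogenic carbons. The chosen cut instead makes C3′ and C4′ together in an annulation that is known to favour cis. Acid 23 has one ring and two stereocentres; 29 is made from a phenol in one step. The forward step needs catalyst control of the enolate face over the influence of C3, and conditions that do not epimerize the cis lactone.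

**23 to 19.** The carboxymethyl group is traced to an allyl group (23 from 22 from 20). The lactone O1–C2 bond is then cut to give phenol silyl ester 19. The allyl group is used because no enolizable ester can be present when the alkyne is oxidized under strong base (see 16 below). The forward steps are an alkene cleavage, an aldehyde oxidation and an acid-catalysed lactonization.

**19 to 16 and 17 (key disconnection).** Ring A is removed by cutting C4a–C8a, C5–C6 and C8–C8a. This leaves siloxyalkyne 16 and 3-ethoxycyclobut-2-en-1-one 17. A Friedel–Crafts union of a phloroglucinol with a C4 cation would be shorter but would give no control at C4. Building the arene on an existing C4 centre keeps C3 and C4 fixed and gives the three oxygens differentiated (OH, OSi, OEt). The forward reaction must be regioselective and neutral.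

**16 to 9.** The C5–O bond is traced to the terminal alkyne of acid 14 by acetylide oxidation and silylation. The carboxyl group travels as its lithium salt and leaves as the silyl ester. The C3–C3′ bond is then cut to give imide 9 and allyl iodide 10 (12 from 9), with the oxazolidinone setting C3. A one-step route to both centres, the Nicholas alkylation of a succinate imide boron enolate with a Co2(CO)6-complexed propargylic cation, was set aside for two reasons. It favours the syn adduct, which corresponds to the trans lactone. It would also leave two enolizable esters in the molecule during ynolate formation.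

**9 to 1, 2 and 4.** The imide comes from acid 6, and 6 from Meldrum's acid adduct 5. The C4–alkyne bond of 5 is cut to give benzylidene 3 and ethynyltrimethylsilane 4. Compound 3 is the Knoevenagel product of 4-methoxybenzaldehyde 1 and Meldrum's acid 2. The forward conjugate alkynylation must set C4 by catalyst control.

**29 to 24.** The sulfone is cut at the benzylic C–C and C–S bonds to phenol 27, aldehyde 1 and a sulfinate salt. Phenol 27 comes from commercial 1,2,3,4-tetramethoxybenzene 24 by C–H oxygenation through the aryllithium. The difficult pentaoxygenated ring is thus bought almost complete.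

## Roads not taken

**Alternative 1:** Both pyranone rings are cut at once to the 1,3-diynamide A1 and two quinone methides, the dimethoxy compound A2 and 31. Forward, a chiral phosphoric acid would mediate two successive [4+2] additions to give the bis(2-amido-4H-chromene) A3.
- Merits: this is the shortest route. The C3–C3′ bond is already present in the diyne, and both carbonyl carbons arrive at the right oxidation level.
- Weak points: C3 and C3′ stay sp2 in A3. Their configuration would come from protonation during hydrolysis of two ketene N,O-acetals, which most plausibly gives the trans lactones. The two additions must also be hetero-selective (A2 first, then 31), and the second must occur at a hindered enyne next to an existing stereocentre.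
- Comparison: it is clearly better in step count and convergence. The chosen plan offers in return explicit control of C3 (auxiliary) and of C3′ with C4′ (cis-selective annulation), which Alternative 1 does not provide.

**Alternative 2:** C2–C3 and C2′–C3′ are cut, so that both carbonyl carbons come from dichloroketene adding across the (E)-tetraarylbutene A4 to give cyclobutanone A5.
- Merits: the C3/C3′ relationship is inherited stereospecifically from the alkene geometry. No bond has to be made between two stereocentres.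
- Weak points: A4 needs two benzhydrylic stereocentres in a 1,4-relationship, each with two very similar electron-rich aryl groups, and there is no reliable way to set them. The ketene must also choose the alkene face by acyclic induction from both sides at once. Hindered (E)-alkenes are poor partners for dichloroketene, and the polymethoxyarenes may be acylated instead. Ring cleavage, dechlorination and two ortho-demethylations would follow.
- Comparison: it handles the C3–C3′ bond better than the chosen plan, which must build ring A′ next to an existing centre. It moves the hard stereochemical problem to C4 and C4′, where the chosen plan uses catalyst and auxiliary control.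

**Alternative 3:** Ring A′ is cut at C8′–C8a′ and traced to the squarate-derived 4-hydroxycyclobutenone A6. On heating, A6 would open to a dienylketene and close to the hydroquinone A7.
- Merits: the hexasubstituted pentaoxygenated ring is built from a squarate under neutral conditions with fixed regiochemistry. This avoids needing a pentaoxygenated benzene as a building block.
- Weak points: A7 is an air-sensitive hydroquinone. C2′ is an acetal and C2 an ether carbon, so both must later be oxidized in the presence of that ring. The whole ring A half, with C3 and C4, would still have to be attached at a methylene carbon with no control element nearby.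
- Comparison: it is better than the chosen plan for the tetraoxygenated ring, which the chosen plan obtains by lithiation and oxidation of a bought tetramethoxybenzene. The chosen plan offers in return that all sp3 centres and oxidation levels of the first half are settled before its arene exists.

Key step: step 8

Assumptions:
- The sense of induction in steps 2 and 14 is assumed as written; if it is the opposite, the antipodal ligand or triazolium salt is used.
- 3-Ethoxycyclobut-2-en-1-one 17 is taken as a purchasable reagent.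

Step 1
Reactants: 1 4-methoxybenzaldehyde; 2 2,2-dimethyl-1,3-dioxane-4,6-dione (Meldrum's acid)
Product: 3 5-[(4-methoxyphenyl)methylidene]-2,2-dimethyl-1,3-dioxane-4,6-dione
Conditions: H2O, 75 °C
Reagents that add atoms: none
Why: Knoevenagel condensation of an aromatic aldehyde with the strongly C–H acidic Meldrum's acid; the product should precipitate, which limits bis-addition.

Step 2
Reactants: 3 5-[(4-methoxyphenyl)methylidene]-2,2-dimethyl-1,3-dioxane-4,6-dione; 4 ethynyltrimethylsilane
Product: 5 5-[(1R)-1-(4-methoxyphenyl)-3-(trimethylsilyl)prop-2-yn-1-yl]-2,2-dimethyl-1,3-dioxane-4,6-dione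
Conditions: Rh(acac)(C2H4)2 (5 mol %), (S)-3,5-Xyl-MeO-BIPHEP (6 mol %), 1,4-dioxane, rt
Reagents that add atoms: none
Why: Rhodium-catalysed asymmetric conjugate alkynylation of an arylidene Meldrum's acid with a silylacetylene; the bisphosphine on the alkynylrhodium species selects one face of the acceptor and so sets C4.

Step 3
Reactants: 5 5-[(1R)-1-(4-methoxyphenyl)-3-(trimethylsilyl)prop-2-yn-1-yl]-2,2-dimethyl-1,3-dioxane-4,6-dione
Product: 6 (3R)-3-(4-methoxyphenyl)-5-(trimethylsilyl)pent-4-ynoic acid
Conditions: DMF/H2O (10:1), 100 °C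
Reagents that add atoms: water, O
Why: Hydrolytic opening of the Meldrum's acid and decarboxylation of the malonic half-acid under neutral conditions; the C4 hydrogen is not acidic enough to epimerize.

Step 4
Reactants: 6 (3R)-3-(4-methoxyphenyl)-5-(trimethylsilyl)pent-4-ynoic acid; 7 (R)-4-benzyl-1,3-oxazolidin-2-one
Product: 9 (4R)-4-benzyl-3-[(3R)-3-(4-methoxyphenyl)-5-(trimethylsilyl)pent-4-ynoyl]-1,3-oxazolidin-2-one, via pivalic mixed anhydride 8 (not isolated)
Conditions: t-BuCOCl, Et3N, THF, −20 °C; then 7, LiCl, rt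
Reagents that add atoms: none
Why: Standard N-acylation of an oxazolidinone through a pivalic mixed anhydride with LiCl/Et3N; no stereocentre is touched.

Step 5
Reactants: 9 (4R)-4-benzyl-3-[(3R)-3-(4-methoxyphenyl)-5-(trimethylsilyl)pent-4-ynoyl]-1,3-oxazolidin-2-one; 10 3-iodoprop-1-ene (allyl iodide)
Product: 12 (4R)-4-benzyl-3-[(2R,3R)-3-(4-methoxyphenyl)-2-(prop-2-en-1-yl)-5-(trimethylsilyl)pent-4-ynoyl]-1,3-oxazolidin-2-one, via sodium Z-enolate 11 (not isolated)
Conditions: NaN(SiMe3)2, THF, −78 °C; then 10, −78 → −40 °C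
Reagents that add atoms: none
Why: Evans alkylation; the chelated Z-enolate is attacked by allyl iodide on the face opposite the benzyl group of the (R)-auxiliary, which sets C3 and gives the 3,4-anti relationship that later becomes the cis lactone. Auxiliary control should override the weak bias of the C4 centre.

Step 6
Reactants: 12 (4R)-4-benzyl-3-[(2R,3R)-3-(4-methoxyphenyl)-2-(prop-2-en-1-yl)-5-(trimethylsilyl)pent-4-ynoyl]-1,3-oxazolidin-2-one
Product: 14 (2R,3S)-3-(4-methoxyphenyl)-2-(prop-2-en-1-yl)pent-4-ynoic acid, via silylated acid 13 (not isolated)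
Conditions: LiOH, H2O2, THF/H2O, 0 °C; Na2SO3; then K2CO3 (cat.), MeOH, rt; aq. HCl work-up
Reagents that add atoms: hydrogen peroxide, OO
Why: Hydroperoxide cleaves the exocyclic imide carbonyl without epimerizing C3, and methanolic carbonate then removes the alkynyl silyl group. The descriptor at the propargylic carbon changes from R to S only because the substituent priorities change.

Step 7
Reactants: 14 (2R,3S)-3-(4-methoxyphenyl)-2-(prop-2-en-1-yl)pent-4-ynoic acid
Product: 16 triisopropylsilyl (2R,3R)-3-(4-methoxyphenyl)-2-(prop-2-en-1-yl)-5-[(triisopropylsilyl)oxy]pent-4-ynoate, via dilithium ynolate carboxylate 15 (not isolated)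
Conditions: LiN(SiMe3)2 (3.1 equiv), THF/DMPU, −78 °C; t-BuOOH (1.05 equiv), −78 → 0 °C; i-Pr3SiOTf (2.3 equiv), −78 → 0 °C; NaHCO3 work-up
Reagents that add atoms: tert-butyl hydroperoxide, CC(C)(C)OO; triisopropylsilyl trifluoromethanesulfonate, CC(C)[Si](C(C)C)(C(C)C)OS(=O)(=O)C(F)(F)F
Why: Oxidation of a lithium acetylide by LiOO-t-Bu to the ynolate, then O-silylation with a bulky silyl triflate, is the standard route to siloxyalkynes. The carboxylate is inert to the base, the peroxide and the ynolate (its α-hydrogen is not removed by LiN(SiMe3)2) and is capped as the silyl ester in the same operation.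

Step 8
Reactants: 16 triisopropylsilyl (2R,3R)-3-(4-methoxyphenyl)-2-(prop-2-en-1-yl)-5-[(triisopropylsilyl)oxy]pent-4-ynoate; 17 3-ethoxycyclobut-2-en-1-one
Product: 19 triisopropylsilyl (2R)-2-[(R)-{4-ethoxy-2-hydroxy-6-[(triisopropylsilyl)oxy]phenyl}(4-methoxyphenyl)methyl]pent-4-enoate, via 4-vinylcyclobutenone 18 (not isolated)
Conditions: toluene, 80 → 110 °C, Ar
Reagents that add atoms: none
Why: Danheiser benzannulation; the closest known reaction type is the resorcinol synthesis from trialkylsilyloxyalkynes and cyclobutenone-derived vinylketenes. Thermal 4π-opening of 17 gives 3-ethoxybuta-1,3-dien-1-one; the nucleophilic β-carbon of the siloxyalkyne (future C4a) bonds to the ketene carbonyl carbon (future C8a) and the oxygen-bearing carbon (C5) to the ketene α-carbon (C6) in a [2+2] addition that gives 18. Reversible 4π-opening of 18 gives a dienylketene, and its 6π-electrocyclic closure forms C8–C8a; tautomerization of the cyclohexadienone then gives the phenol. The one ring formed is thus closed by a 6π-electrocyclization. No stereocentre is created, and C3 and C4 are safe because the medium is neutral and aprotic. The regiochemistry needed (OH on C8a, silyloxy on C5, ethoxy on C7) follows from the polarization of the ynol ether and the ketene. The alkene and the silyl ester are spectators; any closure of the new phenol onto the silyl ester would only anticipate step 9.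

Step 9
Reactants: 19 triisopropylsilyl (2R)-2-[(R)-{4-ethoxy-2-hydroxy-6-[(triisopropylsilyl)oxy]phenyl}(4-methoxyphenyl)methyl]pent-4-enoate
Product: 20 (3R,4R)-7-ethoxy-4-(4-methoxyphenyl)-3-(prop-2-en-1-yl)-5-[(triisopropylsilyl)oxy]-3,4-dihydro-2H-chromen-2-one
Conditions: TsOH·H2O (cat.), toluene, 60 °C
Reagents that add atoms: none
Why: Acid-catalysed lactonization of an ortho-hydroxyaryl propanoate, favoured by the substituents on C3 and C4. The labile silyl ester is the acyl donor and the aryl silyl ether should survive catalytic acid; C3 is not enolized, so the cis relationship is kept.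

Step 10
Reactants: 20 (3R,4R)-7-ethoxy-4-(4-methoxyphenyl)-3-(prop-2-en-1-yl)-5-[(triisopropylsilyl)oxy]-3,4-dihydro-2H-chromen-2-one
Product: 22 [(3R,4R)-7-ethoxy-4-(4-methoxyphenyl)-2-oxo-5-[(triisopropylsilyl)oxy]-3,4-dihydro-2H-chromen-3-yl]acetaldehyde, via vicinal diol 21 (not isolated)
Conditions: OsO4 (cat.), NaIO4, 2,6-lutidine, 1,4-dioxane/H2O, rt
Reagents that add atoms: osmium tetroxide, O=[Os](=O)(=O)=O; sodium periodate, [Na+].[O-]I(=O)(=O)=O
Why: Lemieux–Johnson cleavage; OsO4 attacks the terminal alkene and not the arene, and periodate cleaves the diol as it forms, which should outrun attack of the diol on the aryl lactone.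

Step 11
Reactants: 22 [(3R,4R)-7-ethoxy-4-(4-methoxyphenyl)-2-oxo-5-[(triisopropylsilyl)oxy]-3,4-dihydro-2H-chromen-3-yl]acetaldehyde
Product: 23 [(3R,4R)-7-ethoxy-4-(4-methoxyphenyl)-2-oxo-5-[(triisopropylsilyl)oxy]-3,4-dihydro-2H-chromen-3-yl]acetic acid
Conditions: NaClO2, NaH2PO4, 2-methyl-2-butene (large excess), t-BuOH/H2O, 0 °C
Reagents that add atoms: sodium chlorite, [Na+].[O-]Cl=O
Why: Pinnick oxidation under buffered, nearly neutral conditions that leave the lactone and the α-centre alone; the alkene scavenger removes HOCl before it can chlorinate ring A.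

Step 12
Reactants: 24 1,2,3,4-tetramethoxybenzene
Product: 27 2,3,4,5-tetramethoxyphenol, via aryllithium 25 (not isolated), via dimethyl arylboronate 26 (not isolated)
Conditions: n-BuLi, TMEDA, THF, 0 °C; B(OMe)3, −78 °C → rt; then 30% H2O2, AcOH, 0 °C → rt
Reagents that add atoms: hydrogen peroxide, OO
Why: Methoxy-directed ortho-lithiation, borylation and oxidative C–B to C–O conversion; the only aromatic C–H positions are equivalent, so the regiochemistry is fixed.

Step 13
Reactants: 27 2,3,4,5-tetramethoxyphenol; 1 4-methoxybenzaldehyde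
Product: 29 2,3,4,5-tetramethoxy-6-[(4-methoxyphenyl)(4-methylbenzenesulfonyl)methyl]phenol (racemic), via benzhydrol 28 (not isolated)
Conditions: 4-MeC6H4SO2Na (excess), TsOH·H2O, CH2Cl2, rt; 27 added slowly to excess 1
Reagents that add atoms: sodium 4-methylbenzenesulfinate, Cc1ccc(S(=O)[O-])cc1.[Na+]
Why: Acid-mediated ortho-hydroxyalkylation at the single free ring position, then capture of the stabilized benzhydryl cation by sulfinate at sulfur. Excess aldehyde and sulfinate should suppress triarylmethane formation; the stereocentre is lost again in step 14.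

Step 14
Reactants: 23 [(3R,4R)-7-ethoxy-4-(4-methoxyphenyl)-2-oxo-5-[(triisopropylsilyl)oxy]-3,4-dihydro-2H-chromen-3-yl]acetic acid; 29 2,3,4,5-tetramethoxy-6-[(4-methoxyphenyl)(4-methylbenzenesulfonyl)methyl]phenol
Product: 32 (3S,4R)-7-ethoxy-4-(4-methoxyphenyl)-3-[(3S,4R)-5,6,7,8-tetramethoxy-4-(4-methoxyphenyl)-2-oxo-3,4-dihydro-2H-chromen-3-yl]-5-[(triisopropylsilyl)oxy]-3,4-dihydro-2H-chromen-2-one, via acyl imidazole 30 (not isolated), via ortho-quinone methide 31 (not isolated)
Conditions: 1,1′-carbonyldiimidazole, THF, rt; then 29, (5aS,10bR)-2-mesityl-5a,10b-dihydro-4H,6H-indeno[2,1-b][1,2,4]triazolo[4,3-d][1,4]oxazin-2-ium tetrafluoroborate (15 mol %), Cs2CO3, 4 Å MS, THF/toluene, 0 °C → rt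
Reagents that add atoms: none
Why: Carbene-catalysed formal [4+2] annulation of an in situ activated carboxylic acid with an ortho-quinone methide. The acyl azolium from 30 gives a Z-azolium enolate whose open face is fixed by the aminoindanol catalyst (C3′), and endo approach of the oxadiene 31 places the C4′ aryl group cis. Lactonization releases the carbene; the descriptor at C3 changes from R to S only because the new substituent outranks C4.

Step 15
Reactants: 32 (3S,4R)-7-ethoxy-4-(4-methoxyphenyl)-3-[(3S,4R)-5,6,7,8-tetramethoxy-4-(4-methoxyphenyl)-2-oxo-3,4-dihydro-2H-chromen-3-yl]-5-[(triisopropylsilyl)oxy]-3,4-dihydro-2H-chromen-2-one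
Product: 33 (3S,4R)-7-ethoxy-5-hydroxy-4-(4-methoxyphenyl)-3-[(3S,4R)-5,6,7,8-tetramethoxy-4-(4-methoxyphenyl)-2-oxo-3,4-dihydro-2H-chromen-3-yl]-3,4-dihydro-2H-chromen-2-one
Conditions: HF·pyridine, THF, 0 °C → rt
Reagents that add atoms: none
Why: Fluoride cleavage of an aryl silyl ether in an acidic medium, so neither lactone α-centre sees base.

Step 16
Reactants: 33 (3S,4R)-7-ethoxy-5-hydroxy-4-(4-methoxyphenyl)-3-[(3S,4R)-5,6,7,8-tetramethoxy-4-(4-methoxyphenyl)-2-oxo-3,4-dihydro-2H-chromen-3-yl]-3,4-dihydro-2H-chromen-2-one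
Product: 34 (3S,4R)-5,7-dihydroxy-4-(4-hydroxyphenyl)-3-[(3S,4R)-5,6,7,8-tetrahydroxy-4-(4-hydroxyphenyl)-2-oxo-3,4-dihydro-2H-chromen-3-yl]-3,4-dihydro-2H-chromen-2-one (CNP0064734.1)
Conditions: BBr3 (excess), CH2Cl2, −78 °C → rt; degassed aq. HCl work-up under Ar
Reagents that add atoms: none
Why: Lewis acid dealkylation of aryl methyl and ethyl ethers; dihydrocoumarin lactones normally survive, and any opened hydroxy acid should re-close on acidic work-up. Because each arene is locally symmetric, re-closure through either ortho oxygen gives the same compound.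

## Compound list

1 | 4-methoxybenzaldehyde | COc1ccc(C=O)cc1 | starting material
2 | 2,2-dimethyl-1,3-dioxane-4,6-dione (Meldrum's acid) | CC1(C)OC(=O)CC(=O)O1 | starting material
3 | 5-[(4-methoxyphenyl)methylidene]-2,2-dimethyl-1,3-dioxane-4,6-dione | COc1ccc(C=C2C(=O)OC(C)(C)OC2=O)cc1 | intermediate
4 | ethynyltrimethylsilane | C#C[Si](C)(C)C | starting material
5 | 5-[(1R)-1-(4-methoxyphenyl)-3-(trimethylsilyl)prop-2-yn-1-yl]-2,2-dimethyl-1,3-dioxane-4,6-dione | CC1(C)OC(=O)C(C(=O)O1)[C@@H](C#C[Si](C)(C)C)c1ccc(OC)cc1 | intermediate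
6 | (3R)-3-(4-methoxyphenyl)-5-(trimethylsilyl)pent-4-ynoic acid | OC(=O)C[C@@H](C#C[Si](C)(C)C)c1ccc(OC)cc1 | intermediate
7 | (R)-4-benzyl-1,3-oxazolidin-2-one | O=C1N[C@H](Cc2ccccc2)CO1 | starting material
8 | (3R)-3-(4-methoxyphenyl)-5-(trimethylsilyl)pent-4-ynoic 2,2-dimethylpropanoic anhydride | CC(C)(C)C(=O)OC(=O)C[C@@H](C#C[Si](C)(C)C)c1ccc(OC)cc1 | intermediate (not isolated)
9 | (4R)-4-benzyl-3-[(3R)-3-(4-methoxyphenyl)-5-(trimethylsilyl)pent-4-ynoyl]-1,3-oxazolidin-2-one | O=C1OC[C@@H](Cc2ccccc2)N1C(=O)C[C@@H](C#C[Si](C)(C)C)c1ccc(OC)cc1 | intermediate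
10 | 3-iodoprop-1-ene (allyl iodide) | C=CCI | starting material
11 | sodium (Z)-enolate of 9 | [Na+].[O-]/C(=C\[C@@H](C#C[Si](C)(C)C)c1ccc(OC)cc1)N1[C@H](Cc2ccccc2)COC1=O | intermediate (not isolated)
12 | (4R)-4-benzyl-3-[(2R,3R)-3-(4-methoxyphenyl)-2-(prop-2-en-1-yl)-5-(trimethylsilyl)pent-4-ynoyl]-1,3-oxazolidin-2-one | O=C1OC[C@@H](Cc2ccccc2)N1C(=O)[C@H](CC=C)[C@@H](C#C[Si](C)(C)C)c1ccc(OC)cc1 | intermediate
13 | (2R,3R)-3-(4-methoxyphenyl)-2-(prop-2-en-1-yl)-5-(trimethylsilyl)pent-4-ynoic acid | OC(=O)[C@H](CC=C)[C@@H](C#C[Si](C)(C)C)c1ccc(OC)cc1 | intermediate (not isolated)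
14 | (2R,3S)-3-(4-methoxyphenyl)-2-(prop-2-en-1-yl)pent-4-ynoic acid | OC(=O)[C@H](CC=C)[C@@H](C#C)c1ccc(OC)cc1 | intermediate
15 | dilithium (2R,3R)-3-(4-methoxyphenyl)-5-oxido-2-(prop-2-en-1-yl)pent-4-ynoate | [Li+].[Li+].[O-]C(=O)[C@H](CC=C)[C@@H](C#C[O-])c1ccc(OC)cc1 | intermediate (not isolated)
16 | triisopropylsilyl (2R,3R)-3-(4-methoxyphenyl)-2-(prop-2-en-1-yl)-5-[(triisopropylsilyl)oxy]pent-4-ynoate | CC(C)[Si](C(C)C)(C(C)C)OC(=O)[C@H](CC=C)[C@@H](C#CO[Si](C(C)C)(C(C)C)C(C)C)c1ccc(OC)cc1 | intermediate (key-step precursor)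
17 | 3-ethoxycyclobut-2-en-1-one | CCOC1=CC(=O)C1 | starting material
18 | triisopropylsilyl (2R)-2-[(R)-{3-(1-ethoxyethenyl)-4-oxo-2-[(triisopropylsilyl)oxy]cyclobut-1-en-1-yl}(4-methoxyphenyl)methyl]pent-4-enoate (both epimers at the ring sp3 carbon) | CC(C)[Si](C(C)C)(C(C)C)OC(=O)[C@H](CC=C)[C@@H](C1=C(O[Si](C(C)C)(C(C)C)C(C)C)C(C(=C)OCC)C1=O)c1ccc(OC)cc1 | intermediate (not isolated)
19 | triisopropylsilyl (2R)-2-[(R)-{4-ethoxy-2-hydroxy-6-[(triisopropylsilyl)oxy]phenyl}(4-methoxyphenyl)methyl]pent-4-enoate | CC(C)[Si](C(C)C)(C(C)C)OC(=O)[C@H](CC=C)[C@@H](c1c(O)cc(OCC)cc1O[Si](C(C)C)(C(C)C)C(C)C)c1ccc(OC)cc1 | intermediate (key-step product)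
20 | (3R,4R)-7-ethoxy-4-(4-methoxyphenyl)-3-(prop-2-en-1-yl)-5-[(triisopropylsilyl)oxy]-3,4-dihydro-2H-chromen-2-one | C=CC[C@H]1C(=O)Oc2cc(OCC)cc(O[Si](C(C)C)(C(C)C)C(C)C)c2[C@H]1c1ccc(OC)cc1 | intermediate
21 | (3R,4R)-3-(2,3-dihydroxypropyl)-7-ethoxy-4-(4-methoxyphenyl)-5-[(triisopropylsilyl)oxy]-3,4-dihydro-2H-chromen-2-one (both carbinol epimers) | OCC(O)C[C@H]1C(=O)Oc2cc(OCC)cc(O[Si](C(C)C)(C(C)C)C(C)C)c2[C@H]1c1ccc(OC)cc1 | intermediate (not isolated)
22 | [(3R,4R)-7-ethoxy-4-(4-methoxyphenyl)-2-oxo-5-[(triisopropylsilyl)oxy]-3,4-dihydro-2H-chromen-3-yl]acetaldehyde | O=CC[C@H]1C(=O)Oc2cc(OCC)cc(O[Si](C(C)C)(C(C)C)C(C)C)c2[C@H]1c1ccc(OC)cc1 | intermediate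
23 | [(3R,4R)-7-ethoxy-4-(4-methoxyphenyl)-2-oxo-5-[(triisopropylsilyl)oxy]-3,4-dihydro-2H-chromen-3-yl]acetic acid | OC(=O)C[C@H]1C(=O)Oc2cc(OCC)cc(O[Si](C(C)C)(C(C)C)C(C)C)c2[C@H]1c1ccc(OC)cc1 | intermediate
24 | 1,2,3,4-tetramethoxybenzene | COc1ccc(OC)c(OC)c1OC | starting material
25 | (2,3,4,5-tetramethoxyphenyl)lithium | [Li]c1cc(OC)c(OC)c(OC)c1OC | intermediate (not isolated)
26 | dimethyl (2,3,4,5-tetramethoxyphenyl)boronate | COB(OC)c1cc(OC)c(OC)c(OC)c1OC | intermediate (not isolated)
27 | 2,3,4,5-tetramethoxyphenol | COc1cc(O)c(OC)c(OC)c1OC | intermediate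
28 | (2-hydroxy-3,4,5,6-tetramethoxyphenyl)(4-methoxyphenyl)methanol (racemic) | COc1ccc(C(O)c2c(O)c(OC)c(OC)c(OC)c2OC)cc1 | intermediate (not isolated)
29 | 2,3,4,5-tetramethoxy-6-[(4-methoxyphenyl)(4-methylbenzenesulfonyl)methyl]phenol (racemic) | COc1ccc(C(c2c(O)c(OC)c(OC)c(OC)c2OC)S(=O)(=O)c2ccc(C)cc2)cc1 | intermediate
30 | (3R,4R)-7-ethoxy-3-[2-(1H-imidazol-1-yl)-2-oxoethyl]-4-(4-methoxyphenyl)-5-[(triisopropylsilyl)oxy]-3,4-dihydro-2H-chromen-2-one | O=C(C[C@H]1C(=O)Oc2cc(OCC)cc(O[Si](C(C)C)(C(C)C)C(C)C)c2[C@H]1c1ccc(OC)cc1)n1ccnc1 | intermediate (not isolated)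
31 | 2,3,4,5-tetramethoxy-6-[(4-methoxyphenyl)methylidene]cyclohexa-2,4-dien-1-one (alkene geometry not fixed) | COc1ccc(C=C2C(=O)C(OC)=C(OC)C(OC)=C2OC)cc1 | intermediate (not isolated)
32 | (3S,4R)-7-ethoxy-4-(4-methoxyphenyl)-3-[(3S,4R)-5,6,7,8-tetramethoxy-4-(4-methoxyphenyl)-2-oxo-3,4-dihydro-2H-chromen-3-yl]-5-[(triisopropylsilyl)oxy]-3,4-dihydro-2H-chromen-2-one | O=C1Oc2cc(OCC)cc(O[Si](C(C)C)(C(C)C)C(C)C)c2[C@@H](c2ccc(OC)cc2)[C@H]1[C@H]1C(=O)Oc2c(OC)c(OC)c(OC)c(OC)c2[C@H]1c1ccc(OC)cc1 | intermediate
33 | (3S,4R)-7-ethoxy-5-hydroxy-4-(4-methoxyphenyl)-3-[(3S,4R)-5,6,7,8-tetramethoxy-4-(4-methoxyphenyl)-2-oxo-3,4-dihydro-2H-chromen-3-yl]-3,4-dihydro-2H-chromen-2-one | O=C1Oc2cc(OCC)cc(O)c2[C@@H](c2ccc(OC)cc2)[C@H]1[C@H]1C(=O)Oc2c(OC)c(OC)c(OC)c(OC)c2[C@H]1c1ccc(OC)cc1 | intermediate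
34 | (3S,4R)-5,7-dihydroxy-4-(4-hydroxyphenyl)-3-[(3S,4R)-5,6,7,8-tetrahydroxy-4-(4-hydroxyphenyl)-2-oxo-3,4-dihydro-2H-chromen-3-yl]-3,4-dihydro-2H-chromen-2-one | O=C1Oc2cc(O)cc(O)c2[C@@H](c2ccc(O)cc2)[C@H]1[C@H]1C(=O)Oc2c(O)c(O)c(O)c(O)c2[C@H]1c1ccc(O)cc1 | target

## Step count and risks

Total step count: 16. Longest linear sequence: 14 (steps 1–11 and 14–16); steps 12 and 13 form the side branch.

**Step 8 (key step).** The vinylogous-ester stabilization of 17 may slow its ring opening. The temperature then needed could exceed what 16 tolerates (silyl migration to a silylketene, or hydrolysis), and the branched C4 substituent slows the [2+2] capture. Fallback from 16 to 19: the same vinylketene is generated at or below room temperature by 1,4-dehydrochlorination instead of electrocyclic opening. Ethyl (E)-3-ethoxybut-2-enoate is saponified to (E)-3-ethoxybut-2-enoic acid F1 and converted with oxalyl chloride into (E)-3-ethoxybut-2-enoyl chloride F2. Slow addition of F2 to 16 and Et3N in toluene should give cyclobutenone 18, which on gentle warming goes on to 19.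

**Step 7.** The dianion may aggregate or dissolve poorly, so that acetylide oxidation stalls. The silyl ester may also be lost on work-up, freeing a carboxylic acid that adds to the siloxyalkyne. Fallback from 14 to 20: the acid is masked as a base-stable orthoester.
- Esterification of 14 with (3-methyloxetan-3-yl)methanol (DCC, DMAP) gives the (3-methyloxetan-3-yl)methyl ester F3.
- BF3·OEt2 rearranges it to the 2,6,7-trioxabicyclo[2.2.2]octane orthoester F4.
- The step 7 conditions, with one equivalent less of base and silyl triflate, lead through the lithium ynolate F5 (not isolated) to the siloxyalkyne orthoester F6.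
- Heating F6 with 17 gives, through the vinylcyclobutenone F7 (not isolated), the phenol orthoester F8.
- Wet TsOH opens the orthoester and the phenol closes onto the resulting ester, giving 20.

**Step 14.** Catalyst preference and the C3 centre may be mismatched, giving poor facial selectivity. Carbonate may epimerize C3 of the cis lactone, and the donor-rich quinone methide of uncertain geometry may react slowly.

**Step 2.** The p-methoxy group deactivates the acceptor, so enantioselectivity or conversion may be low, and the alkyne may dimerize. Fallback from 3 to 9: resolution through the auxiliary.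
- Me3SiC≡CMgBr adds to 3 to give the racemic adduct F9.
- Step 3 conditions give the racemic acid F10.
- Acylation of 7 through the racemic mixed anhydride F11 gives 9 together with its C3-epimeric imide F12.
- The two are separated by chromatography or crystallization and 9 is carried on.

**Step 11.** Hypochlorous acid may chlorinate the electron-rich ring A before the scavenger intercepts it. Fallback from 22 to 32: the acid is bypassed. Aldehyde 22 is used directly in step 14 under oxidative carbene catalysis, with the same triazolium salt, Cs2CO3, 29 and 3,3′,5,5′-tetra-tert-butyldiphenoquinone as oxidant. The acyl azolium then forms from the aldehyde.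

**Step 16.** Sevenfold dealkylation may be incomplete, the ethyl ether being the slowest, and the 1,2,3,4-tetrahydroxybenzene ring may oxidize in air during isolation. Fallback from 33 to 34: the product is isolated in protected form. The crude BBr3 product is acetylated under argon (Ac2O, pyridine, 0 °C) to the octaacetate F13. F13 can be purified and checked for complete dealkylation, and is then deacetylated with HCl in MeOH to 34.

## Further compounds

F1 | step 8 | (E)-3-ethoxybut-2-enoic acid | CCO/C(C)=C/C(O)=O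
F2 | step 8 | (E)-3-ethoxybut-2-enoyl chloride | CCO/C(C)=C/C(Cl)=O
F3 | step 7 | (3-methyloxetan-3-yl)methyl (2R,3S)-3-(4-methoxyphenyl)-2-(prop-2-en-1-yl)pent-4-ynoate | CC1(COC(=O)[C@H](CC=C)[C@@H](C#C)c2ccc(OC)cc2)COC1
F4 | step 7 | 1-[(4R,5S)-5-(4-methoxyphenyl)hept-1-en-6-yn-4-yl]-4-methyl-2,6,7-trioxabicyclo[2.2.2]octane | CC12COC(OC1)(OC2)[C@H](CC=C)[C@@H](C#C)c1ccc(OC)cc1
F5 | step 7 | lithium (3R,4R)-3-(4-methoxyphenyl)-4-(4-methyl-2,6,7-trioxabicyclo[2.2.2]octan-1-yl)hept-6-en-1-yn-1-olate | [Li+].CC12COC(OC1)(OC2)[C@H](CC=C)[C@@H](C#C[O-])c1ccc(OC)cc1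
F6 | step 7 | 1-[(4R,5R)-5-(4-methoxyphenyl)-7-[(triisopropylsilyl)oxy]hept-1-en-6-yn-4-yl]-4-methyl-2,6,7-trioxabicyclo[2.2.2]octane | CC12COC(OC1)(OC2)[C@H](CC=C)[C@@H](C#CO[Si](C(C)C)(C(C)C)C(C)C)c1ccc(OC)cc1
F7 | step 7 | 4-(1-ethoxyethenyl)-2-[(1R,2R)-1-(4-methoxyphenyl)-2-(4-methyl-2,6,7-trioxabicyclo[2.2.2]octan-1-yl)pent-4-en-1-yl]-3-[(triisopropylsilyl)oxy]cyclobut-2-en-1-one | CC12COC(OC1)(OC2)[C@H](CC=C)[C@@H](C1=C(O[Si](C(C)C)(C(C)C)C(C)C)C(C(=C)OCC)C1=O)c1ccc(OC)cc1
F8 | step 7 | 5-ethoxy-2-[(1R,2R)-1-(4-methoxyphenyl)-2-(4-methyl-2,6,7-trioxabicyclo[2.2.2]octan-1-yl)pent-4-en-1-yl]-3-[(triisopropylsilyl)oxy]phenol | CC12COC(OC1)(OC2)[C@H](CC=C)[C@@H](c1c(O)cc(OCC)cc1O[Si](C(C)C)(C(C)C)C(C)C)c1ccc(OC)cc1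
F9 | step 2 | 5-[1-(4-methoxyphenyl)-3-(trimethylsilyl)prop-2-yn-1-yl]-2,2-dimethyl-1,3-dioxane-4,6-dione (racemic) | CC1(C)OC(=O)C(C(=O)O1)C(C#C[Si](C)(C)C)c1ccc(OC)cc1
F10 | step 2 | 3-(4-methoxyphenyl)-5-(trimethylsilyl)pent-4-ynoic acid (racemic) | OC(=O)CC(C#C[Si](C)(C)C)c1ccc(OC)cc1
F11 | step 2 | 3-(4-methoxyphenyl)-5-(trimethylsilyl)pent-4-ynoic 2,2-dimethylpropanoic anhydride (racemic) | CC(C)(C)C(=O)OC(=O)CC(C#C[Si](C)(C)C)c1ccc(OC)cc1
F12 | step 2 | (4R)-4-benzyl-3-[(3S)-3-(4-methoxyphenyl)-5-(trimethylsilyl)pent-4-ynoyl]-1,3-oxazolidin-2-one | O=C1OC[C@@H](Cc2ccccc2)N1C(=O)C[C@H](C#C[Si](C)(C)C)c1ccc(OC)cc1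
F0 | step 11 | none | none
F13 | step 16 | octaacetate of 34, (3S,4R)-5,7-diacetoxy-4-(4-acetoxyphenyl)-3-[(3S,4R)-5,6,7,8-tetraacetoxy-4-(4-acetoxyphenyl)-2-oxo-3,4-dihydro-2H-chromen-3-yl]-3,4-dihydro-2H-chromen-2-one | O=C1Oc2cc(OC(C)=O)cc(OC(C)=O)c2[C@@H](c2ccc(OC(C)=O)cc2)[C@H]1[C@H]1C(=O)Oc2c(OC(C)=O)c(OC(C)=O)c(OC(C)=O)c(OC(C)=O)c2[C@H]1c1ccc(OC(C)=O)cc1
A1 | alternative 1 | N,N′-(buta-1,3-diyne-1,4-diyl)bis(N-methylmethanesulfonamide) | CN(C#CC#CN(C)S(C)(=O)=O)S(C)(=O)=O
A2 | alternative 1 | 3,5-dimethoxy-6-[(4-methoxyphenyl)methylidene]cyclohexa-2,4-dien-1-one | COc1ccc(C=C2C(=O)C=C(OC)C=C2OC)cc1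
A3 | alternative 1 | 5,5′,6′,7,7′,8′-hexamethoxy-4,4′-bis(4-methoxyphenyl)-2,2′-bis[methyl(methylsulfonyl)amino]-4H,4′H-3,3′-bichromene | CS(=O)(=O)N(C)C1=C(C2=C(N(C)S(C)(=O)=O)Oc3c(OC)c(OC)c(OC)c(OC)c3[C@H]2c2ccc(OC)cc2)[C@H](c2ccc(OC)cc2)c2c(OC)cc(OC)cc2O1
A4 | alternative 2 | (E)-1,4-bis(4-methoxyphenyl)-1-(2,3,4,5,6-pentamethoxyphenyl)-4-(2,4,6-trimethoxyphenyl)but-2-ene | COc1cc(OC)c([C@@H](c2ccc(OC)cc2)/C=C/[C@H](c2ccc(OC)cc2)c2c(OC)c(OC)c(OC)c(OC)c2OC)c(OC)c1
A5 | alternative 2 | trans-2,2-dichloro-3-[(4-methoxyphenyl)(pentamethoxyphenyl)methyl]-4-[(4-methoxyphenyl)(2,4,6-trimethoxyphenyl)methyl]cyclobutan-1-one | O=C1[C@@H]([C@H](c2ccc(OC)cc2)c2c(OC)cc(OC)cc2OC)[C@H]([C@H](c2ccc(OC)cc2)c2c(OC)c(OC)c(OC)c(OC)c2OC)C1(Cl)Cl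
A6 | alternative 3 | 4-hydroxy-2,3-dimethoxy-4-[4-(4-methoxyphenyl)-3,3a,4,7a-tetrahydro-2H-furo[2,3-b]pyran-5-yl]cyclobut-2-en-1-one | COc1ccc([C@H]2[C@H]3CCO[C@H]3OC=C2C2(O)C(OC)=C(OC)C2=O)cc1
A7 | alternative 3 | 6,7-dimethoxy-4-(4-methoxyphenyl)-2,3,3a,9a-tetrahydro-4H-furo[2,3-b]chromene-5,8-diol | COc1ccc([C@H]2[C@H]3CCO[C@H]3Oc3c(O)c(OC)c(OC)c(O)c32)cc1
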